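All runs come from a simulation for an exercise; noise was put on by code.

A small charge of Z, the north-west flask, is to run for 16 min. Z and L give X, with E as catalyst.

| flask | Z | L | E | X | time |
|---|---|---|---|---|---|
| north-east | 0.150 M | 0.225 M | 0.00750 M |  |  |
| west | 0.0600 M | 0.135 M | 0.00750 M |  |  |
| south-west | 0.150 M | 0.225 M | 0.00750 M | 0.0450 M |  |
| south | 0.450 M | 0.225 M | 0.00750 M |  |  |
| north-west | 0.0750 M | 0.110 M | 0.00750 M |  | 16 min |

| run | time / min | [X] / M |
|---|---|---|
| north-east run | 2.0 | 0.0190 |
| north-east run | 4.0 | 0.0343 |
| north-east run | 6.0 | 0.0465 |
| north-east run | 8.0 | 0.0572 |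
| north-east run | 10 | 0.0652 |
| north-east run | 12 | 0.0728 |
| north-east run | 14 | 0.0796 |
| north-east run | 16 | 0.0849 |
| west run | 2.0 | 0.0049 |
| west run | 4.0 | 0.0100 |
| west run | 6.0 | 0.0145 |
| west run | 8.0 | 0.0169 |
| west run | 10 | 0.0210 |
| west run | 12 | 0.0242 |
| west run | 14 | 0.0261 |
| west run | 16 | 0.0291 |
| south-west run | 2.0 | 0.0622 |
| south-west run | 4.0 | 0.0788 |
| south-west run | 6.0 | 0.0918 |
| south-west run | 8.0 | 0.1012 |
| south-west run | 10 | 0.1110 |
| south-west run | 12 | 0.1183 |
| south-west run | 14 | 0.1247 |
| south-west run | 16 | 0.1303 |
| south run | 2.0 | 0.0360 |
| south run | 4.0 | 0.0650 |
| south run | 6.0 | 0.0882 |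
| south run | 8.0 | 0.1068 |
| south run | 10 | 0.1233 |
| south run | 12 | 0.1365 |
| south run | 14 | 0.1470 |
| south run | 16 | 0.1564 |

(each reading ± 4 × 10⁻⁴ M)

- Overall: Z + L -> X, with E as catalyst.
- Constant volume, constant temperature.
- The analysis sees a species whether free or bound.
- "The second partner" is L.
- An order is taken over about fifteen percent of the charge, up and down.

- apparent order in [L] of the starting rate, round the charge of the north-east run (the rate where two percent of its Z have turned into X)
- apparent order in [Z] of the starting rate, round the charge of the north-east run (the rate where two percent of its Z have turned into X) (one fixed amount of X, the same in the runs compared)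
- the west run starts with 0.0900 M less of Z and of L than the north-east run, and with no X. Compared where both hold the same amount of Z, once fifteen percent of what the west run was charged with has turned into X, is the west run faster, slower or alike (within a tenth)?
- X in the north-west run at 16 min, as a share of the Z charged

**Which run stands nearest?** The west run: it was charged with 0.0600 M of Z against the north-west 0.0750 M, and it has a reading at 16 min.

**What do you take from it?** One number. Let f be the share of charged Z turned into X, u the share left, and λ the charge of L per charge of Z. The integrated second-order law reads ln[(λ − f)/(λu)] = (L charged − Z charged)/W. The west reading gives W = 0.178 M. I call this the window charge: the equal charge of Z and L that this law turns half over in 16 min. A larger W means a slower window. Read across the whole window, it takes in whatever elapsed time does to the rate.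

**And the north-west flask?** Here λ is 1.47, so Z is the limiting reagent. Solving the law with the west W gives a first answer of f = 40.5%.

**But is W constant?** No. The south run's reading gives 0.296 M, larger than the west value, at a mean Z of 0.372 M against 0.0454 M. A straight line through these two runs has slope 0.360.

**So go round again.** The first answer puts the north-west mean Z at 0.0598 M. The line then gives W = 0.183 M, and the law gives f = 39.8%. That is my answer.

**What does the forecast say?** It gives 40%, a little above mine, with orders of 1 in L and 0.7 in Z, and the west run faster. Its ground for that last call: “The rate therefore depends on elapsed time, not just composition”.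

**What runs in the flask?**

    E + Z + L → X + E (55.92 L² mol⁻² min⁻¹)
    E + Z ⇌ EZ, settled at all times (2.430 L mol⁻¹)
    E → Zu (0.01512 min⁻¹)

The north-west flask ends at 38.7%, 1.1 percentage points below my second answer. Round the north-east charge the orders are 1.0 in L and 0.76 in Z, and the west run is faster, at 1.3 times the north-east rate at equal Z. Round the north-east charge the order in Z stands at 0.76; in the same reckoning with the tying up of E + Z as EZ taken away it stands at 1.0. Carried to the north-east run, the west W gives 61.1%. The line then gives W = 0.199 M and f = 57.8%, where its reading at 16 min stands at 56.6%.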